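## Retrosynthetic overview

1. δ-Lactone C–O bond, formed last: the target comes from a 7-substituted 2-oxabicyclo[2.2.1]heptan-6-one by Baeyer–Villiger insertion of O between the ketone carbon and the O-bearing bridgehead.
2. Oxolane C–O bond, the key bond: the oxanorbornanone comes from a 2-chlorocyclopentanone that carries a free α-hydroxy ester. The OH captures the derived oxyallyl cation.
3. Quaternary C–CH bond: the chloroketone comes from a decalin tertiary alcohol (as its tertiary radical) and an (R,R)-4-substituted 2-chlorocyclopent-2-enone.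
4. The decalinol comes from a carbonyl-ene closure of ring B. Its precursor comes from an (S)-allylsilane and MVK (Sakurai reaction with chirality transfer), and ring A is 3-methylcyclohexenone.
5. The chloroenone comes from cyclopentene and methyl glyoxylate by asymmetric ene reaction, allylic oxidation and α-chlorination. Ring order: A (bought), B, cyclopentane (bought), oxolane, lactone.

Assumption: 4 is bought as a catalogue organosilane, and the ligand antipode named in step 5 is the one predicted from the sense of induction known for the closest substrates.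

## Route

Step 1
Reactants: 1 3-methylcyclohex-2-en-1-one
Product: 3 3,3-dimethylcyclohex-1-en-1-yl trifluoromethanesulfonate, via bromomagnesium enolate 2 (not isolated)
Conditions: MeMgBr, CuI (10 mol %), THF, −20 °C; then PhNTf2, −20 °C to rt
Reagents that add atoms: methylmagnesium bromide C[Mg]Br; N-phenylbis(trifluoromethanesulfonimide) O=S(=O)(N(c1ccccc1)S(=O)(=O)C(F)(F)F)C(F)(F)F
Why: Copper-catalysed conjugate addition builds the gem-dimethyl carbon and leaves a regiodefined enolate on the hindered side, which is O-triflated in the same flask (conjugate addition/enolate trapping); no stereocentre is formed.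

Step 2
Reactants: 3 3,3-dimethylcyclohex-1-en-1-yl trifluoromethanesulfonate; 4 (1-chloroethyl)triethylsilane (racemic)
Product: 6 triethyl[(1S)-1-(3,3-dimethylcyclohex-1-en-1-yl)ethyl]silane, via 1-(triethylsilyl)ethylmagnesium chloride 5 (not isolated)
Conditions: 4, Mg, Et2O, reflux; then 3, PdCl2(PPFA) (1 mol %, ligand of the handedness that delivers the (S)-allylsilane), Et2O, 0 °C
Reagents that add atoms: none
Why: Asymmetric Kumada (Grignard) cross-coupling: the configurationally labile secondary α-silyl Grignard reagent undergoes dynamic kinetic resolution on the chiral ferrocenylphosphine–Pd catalyst, which sets the (S) C–Si stereocentre.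

Step 3
Reactants: 6 triethyl[(1S)-1-(3,3-dimethylcyclohex-1-en-1-yl)ethyl]silane; 7 methyl vinyl ketone
Product: 8 4-[(1S,2E)-2-ethylidene-6,6-dimethylcyclohexyl]butan-2-one
Conditions: TiCl4 (1.1 equiv), CH2Cl2, −78 °C
Reagents that add atoms: none
Why: Hosomi–Sakurai conjugate allylation: the ring CH (γ-carbon) attacks the unhindered CH2 of Ti-activated MVK anti to the C–Si bond (anti-SE2'), so the silane chirality is relayed to the ring CH (S) and the (E)-ethylidene is formed, while leakage through the other rotamer gives (R,Z)-8, which becomes a separable diastereomer in step 4.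

Step 4
Reactants: 8 4-[(1S,2E)-2-ethylidene-6,6-dimethylcyclohexyl]butan-2-one
Product: 9 (1R,2S,4aS)-1,2,5,5-tetramethyl-1,2,3,4,4a,5,6,7-octahydronaphthalen-2-ol
Conditions: Me2AlCl (1.2 equiv), CH2Cl2, −78 to −20 °C
Reagents that add atoms: none
Why: Type I intramolecular carbonyl-ene reaction (the α-ambrinol cyclisation) with a proton-scavenging Lewis acid: the ethylidene CH attacks the ketone on the face that carries the axial side chain while the oxygen takes the axial H of the ring CH2, so the alkene lands only at C8=C8a, the (E)-methyl ends equatorial (H-1 cis to H-4a), and the carbinol configuration (OH axial) does not matter because it is erased in step 8.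

Step 5
Reactants: 10 cyclopentene; 11 methyl glyoxylate (freshly cracked from its methyl hemiacetal)
Product: 12 methyl (2R)-2-[(1R)-cyclopent-2-en-1-yl]-2-hydroxyacetate
Conditions: [Cu((R,R)-t-Bu-box)](SbF6)2 (10 mol %), CH2Cl2, rt
Reagents that add atoms: none
Why: Catalytic enantioselective glyoxylate-ene reaction with a chelating Cu(II)-bis(oxazoline) Lewis acid, a reaction shown for cyclic 1,2-disubstituted alkenes: the catalyst fixes the aldehyde face (carbinol R), and the transition state that keeps the chelated ester away from the ring CH2 groups gives the like (R,R) diastereomer.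

Step 6
Reactants: 12 methyl (2R)-2-[(1R)-cyclopent-2-en-1-yl]-2-hydroxyacetate
Product: 13 methyl (2R)-2-hydroxy-2-[(1R)-4-oxocyclopent-2-en-1-yl]acetate
Conditions: Rh2(cap)4 (1 mol %), t-BuOOH (70 % aq, 5 equiv), CH2Cl2, rt
Reagents that add atoms: tert-butyl hydroperoxide CC(C)(C)OO
Why: Dirhodium caprolactamate/TBHP allylic oxidation, which tolerates free secondary alcohols: H-abstraction occurs at the open ring CH2 rather than at the tertiary C–H deactivated by the hydroxy ester, the peroxyl radical is captured at the allyl terminus remote from the substituent, and no stereocentre is touched.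

Step 7
Reactants: 13 methyl (2R)-2-hydroxy-2-[(1R)-4-oxocyclopent-2-en-1-yl]acetate
Product: 14 methyl (2R)-2-[(1R)-3-chloro-4-oxocyclopent-2-en-1-yl]-2-hydroxyacetate
Conditions: PhICl2 (1.1 equiv), pyridine, CH2Cl2, 0 °C to rt
Reagents that add atoms: (dichloroiodo)benzene ClI(Cl)c1ccccc1
Why: α-Chlorination of an enone by chlorination and pyridine-induced dehydrochlorination (addition–elimination), which raises the acceptor reactivity and places the leaving group needed in step 9 without disturbing the γ-stereocentre.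

Step 8
Reactants: 9 (1R,2S,4aS)-1,2,5,5-tetramethyl-1,2,3,4,4a,5,6,7-octahydronaphthalen-2-ol; 14 methyl (2R)-2-[(1R)-3-chloro-4-oxocyclopent-2-en-1-yl]-2-hydroxyacetate
Product: 16 methyl (2R)-2-{(1R,2R,3R)-3-chloro-4-oxo-2-[(1S,2R,4aS)-1,2,5,5-tetramethyl-1,2,3,4,4a,5,6,7-octahydronaphthalen-2-yl]cyclopentyl}-2-hydroxyacetate, via benzoxazoline adduct 15 (not isolated)
Conditions: 9 (1.3 equiv), 5,7-di-tert-butyl-3-phenylbenzoxazolium BF4 (1.2 equiv), pyridine, MTBE, rt; then 14, [Ir(ppy)2(dtbbpy)]PF6 (1 mol %), quinuclidine (10 mol %), MTBE/DMA, 450 nm, rt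
Reagents that add atoms: none
Why: Photoredox deoxygenative Giese addition of an NHC-activated tertiary alcohol: oxidation, deprotonation and β-scission of 15 give the tertiary decalinyl radical, which adds to the enone β-carbon anti to the ring side chain (sets the ring CH) and through the decalin face anti to the vicinal methyl (anti rule for β-substituted cyclic radicals, large group equatorial, sets the quaternary carbon), and reduction–protonation leaves the 2-chloroketone, drawn as the trans epimer, whose C–Cl configuration is erased in step 9.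

Step 9
Reactants: 16 methyl (2R)-2-{(1R,2R,3R)-3-chloro-4-oxo-2-[(1S,2R,4aS)-1,2,5,5-tetramethyl-1,2,3,4,4a,5,6,7-octahydronaphthalen-2-yl]cyclopentyl}-2-hydroxyacetate
Product: 18 methyl (1R,3R,4R,7R)-6-oxo-7-[(1S,2R,4aS)-1,2,5,5-tetramethyl-1,2,3,4,4a,5,6,7-octahydronaphthalen-2-yl]-2-oxabicyclo[2.2.1]heptane-3-carboxylate, via oxyallyl cation 17 (not isolated)
Conditions: Na2CO3 (2 equiv), (CF3)2CHOH, 0.02 M, 0 °C to rt
Reagents that add atoms: none
Why: Proposed new method: bridging intramolecular oxyallyl etherification, in which enolisation towards the ring CH2 and loss of chloride in the ionising, weakly nucleophilic fluoroalcohol give the cyclopentenyl oxyallyl cation 17; the tethered secondary OH can reach only the terminus next to the decalinyl-bearing carbon (five-membered closure, against an oxetane at the other terminus) and only from the face that carries the side chain, anti to the decalin, so the new C–O bond and the O–CH stereocentre are set by geometry and both chloride epimers converge; the closest known chemistry is the generation of oxyallyl cations from 2-chlorocyclopentanones in fluorinated alcohols with intermolecular capture by alcohols or dienes, together with interrupted-Nazarov trapping, and a tethered alcohol forging a 2-oxanorbornanone has not been shown.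

Step 10
Reactants: 18 methyl (1R,3R,4R,7R)-6-oxo-7-[(1S,2R,4aS)-1,2,5,5-tetramethyl-1,2,3,4,4a,5,6,7-octahydronaphthalen-2-yl]-2-oxabicyclo[2.2.1]heptane-3-carboxylate
Product: 19 methyl (1S,5R,6R,8R)-3-oxo-8-[(1S,2R,4aS)-1,2,5,5-tetramethyl-1,2,3,4,4a,5,6,7-octahydronaphthalen-2-yl]-2,7-dioxabicyclo[3.2.1]octane-6-carboxylate
Conditions: Me3SiOOSiMe3 (1.5 equiv), TMSOTf (10 mol %), 2,6-di-tert-butylpyridine (20 mol %), CH2Cl2, −78 to −40 °C
Reagents that add atoms: bis(trimethylsilyl) peroxide C[Si](C)(C)OO[Si](C)(C)C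
Why: Baeyer–Villiger oxidation with a silyl peroxide, a peracid-free variant that does not epoxidise C=C bonds: the strained, inductively activated ketone forms the Criegee adduct and the α-alkoxy bridgehead carbon migrates with retention in preference to CH2, as in oxanorbornanone oxidations, while the buffered low temperature protects the trisubstituted alkene and the acylal.

## Compound list

1 | 3-methylcyclohex-2-en-1-one | CC1=CC(=O)CCC1 | starting material
2 | bromomagnesium 3,3-dimethylcyclohex-1-en-1-olate | CC1(C)C=C(O[Mg]Br)CCC1 | intermediate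
3 | 3,3-dimethylcyclohex-1-en-1-yl trifluoromethanesulfonate | CC1(C)C=C(OS(=O)(=O)C(F)(F)F)CCC1 | intermediate
4 | (1-chloroethyl)triethylsilane (racemic) | CC(Cl)[Si](CC)(CC)CC | starting material
5 | 1-(triethylsilyl)ethylmagnesium chloride | CC([Mg]Cl)[Si](CC)(CC)CC | intermediate
6 | triethyl[(1S)-1-(3,3-dimethylcyclohex-1-en-1-yl)ethyl]silane | C[C@H]([Si](CC)(CC)CC)C1=CC(C)(C)CCC1 | intermediate
7 | methyl vinyl ketone | CC(=O)C=C | starting material
8 | 4-[(1S,2E)-2-ethylidene-6,6-dimethylcyclohexyl]butan-2-one | C/C=C1\CCCC(C)(C)[C@@H]1CCC(C)=O | intermediate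
9 | (1R,2S,4aS)-1,2,5,5-tetramethyl-1,2,3,4,4a,5,6,7-octahydronaphthalen-2-ol | C[C@]1(O)CC[C@@H]2C(=CCCC2(C)C)[C@H]1C | intermediate
10 | cyclopentene | C1=CCCC1 | starting material
11 | methyl glyoxylate | COC(=O)C=O | starting material
12 | methyl (2R)-2-[(1R)-cyclopent-2-en-1-yl]-2-hydroxyacetate | COC(=O)[C@H](O)[C@H]1C=CCC1 | intermediate
13 | methyl (2R)-2-hydroxy-2-[(1R)-4-oxocyclopent-2-en-1-yl]acetate | COC(=O)[C@H](O)[C@H]1C=CC(=O)C1 | intermediate
14 | methyl (2R)-2-[(1R)-3-chloro-4-oxocyclopent-2-en-1-yl]-2-hydroxyacetate | COC(=O)[C@H](O)[C@H]1C=C(Cl)C(=O)C1 | intermediate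
15 | 5,7-di-tert-butyl-3-phenyl-2-{[(1R,2S,4aS)-1,2,5,5-tetramethyl-1,2,3,4,4a,5,6,7-octahydronaphthalen-2-yl]oxy}-2,3-dihydrobenzoxazole (epimers at the acetal carbon) | C[C@]1(OC2Oc3c(C(C)(C)C)cc(C(C)(C)C)cc3N2c2ccccc2)CC[C@@H]2C(=CCCC2(C)C)[C@H]1C | intermediate
16 | methyl (2R)-2-{(1R,2R,3R)-3-chloro-4-oxo-2-[(1S,2R,4aS)-1,2,5,5-tetramethyl-1,2,3,4,4a,5,6,7-octahydronaphthalen-2-yl]cyclopentyl}-2-hydroxyacetate | COC(=O)[C@H](O)[C@@H]1CC(=O)[C@H](Cl)[C@H]1[C@]2(C)CC[C@@H]3C(=CCCC3(C)C)[C@H]2C | intermediate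
17 | 2-oxidocyclopentenyl (oxyallyl) cation derived from 16 | COC(=O)[C@H](O)[C@@H]1C=C([O-])[CH+][C@H]1[C@]2(C)CC[C@@H]3C(=CCCC3(C)C)[C@H]2C | intermediate
18 | methyl (1R,3R,4R,7R)-6-oxo-7-[(1S,2R,4aS)-1,2,5,5-tetramethyl-1,2,3,4,4a,5,6,7-octahydronaphthalen-2-yl]-2-oxabicyclo[2.2.1]heptane-3-carboxylate | COC(=O)[C@@H]1O[C@H]2C(=O)C[C@@H]1[C@@H]2[C@]1(C)CC[C@@H]2C(=CCCC2(C)C)[C@H]1C | intermediate
19 | methyl (1S,5R,6R,8R)-3-oxo-8-[(1S,2R,4aS)-1,2,5,5-tetramethyl-1,2,3,4,4a,5,6,7-octahydronaphthalen-2-yl]-2,7-dioxabicyclo[3.2.1]octane-6-carboxylate | COC(=O)[C@@H]1O[C@H]2OC(=O)C[C@@H]1[C@@H]2[C@]1(C)CC[C@@H]2C(=CCCC2(C)C)[C@H]1C | target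

Total step count: 10. Longest linear sequence: 7 (steps 1, 2, 3, 4, 8, 9, 10).

## Steps most likely to fail

**Step 9, the proposed new C–O closure.**
- Risks: loss of a proton from the oxyallyl cation to give the β-decalinyl cyclopentenone, capture by solvent, or Favorskii contraction.
- The fallback uses known chemistry. It sets out from 16, comes back at 19, and also bypasses step 10.
- Zn and TMSCl in THF reduce the C–Cl bond and trap the regiodefined enolate, giving methyl (2R)-2-{(1R,5S)-5-decalinyl-3-(trimethylsilyloxy)cyclopent-3-en-1-yl}-2-(trimethylsilyloxy)acetate F1.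
- Rubottom oxidation follows (1.0 equiv dimethyldioxirane, −78 °C, then citric acid in MeOH). It attacks the electron-rich enol ether faster than the hindered alkene, and from the face anti to the decalin, giving the α-hydroxy ketone methyl (2R)-2-{(1R,2R,3R)-3-hydroxy-4-oxo-2-decalinylcyclopentyl}-2-hydroxyacetate F2.
- H5IO6 in wet THF cleaves the ketol to the aldehyde acid (3R,4R)-4-decalinyl-3-[(1R)-1-hydroxy-2-methoxy-2-oxoethyl]-5-oxopentanoic acid F3.
- F3 closes spontaneously to 19 by lactol formation and acylal lactonisation.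

**Step 8, the fragment coupling.**
- Risks: slow condensation of the hindered carbinol with the benzoxazolium salt, and only modest face selectivity at the quaternary carbon.
- The fallback sets out from 9 and comes back at 16. It replaces in-flask activation by an isolable, purifiable radical precursor that fragments by oxidative double decarboxylation.
- Methyl chlorooxoacetate with DMAP and Et3N gives the mixed oxalate methyl (1R,2S,4aS)-1,2,5,5-tetramethyl-1,2,3,4,4a,5,6,7-octahydronaphthalen-2-yl oxalate F4.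
- One equivalent of aqueous CsOH gives the caesium oxalate F5.
- F5 is irradiated with 14, Ir[dF(CF3)ppy]2(dtbbpy)PF6 and water in DME/DMF (blue LED).

**Step 2, the asymmetric cross-coupling.** The chirality relay of step 3 depends on it.
- Risks: low ee with an enol triflate, or homocoupling.
- The fallback sets out from 3, comes back at 8, and bypasses steps 2 and 3.
- Carbonylative Stille coupling (Pd(PPh3)4, CO, Me4Sn, LiCl) gives 1-(3,3-dimethylcyclohex-1-en-1-yl)ethan-1-one F6.
- CBS reduction with (R)-Me-CBS and BH3 gives (1S)-1-(3,3-dimethylcyclohex-1-en-1-yl)ethan-1-ol F7.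
- Esterification gives its picolinate F8.
- Copper-mediated anti-SN2' substitution with [2-(2-methyl-1,3-dioxolan-2-yl)ethyl]magnesium bromide and CuBr·SMe2 delivers 2-{2-[(1S,2E)-2-ethylidene-6,6-dimethylcyclohexyl]ethyl}-2-methyl-1,3-dioxolane F9.
- PPTS in wet acetone unmasks F9 to 8.

## Further compounds

F1 | step 9 | methyl (2R)-2-{(1R,5S)-5-[(1S,2S,4aS)-1,2,5,5-tetramethyl-1,2,3,4,4a,5,6,7-octahydronaphthalen-2-yl]-3-(trimethylsilyloxy)cyclopent-3-en-1-yl}-2-(trimethylsilyloxy)acetate | COC(=O)[C@H](O[Si](C)(C)C)[C@@H]1CC(O[Si](C)(C)C)=C[C@H]1[C@]2(C)CC[C@@H]3C(=CCCC3(C)C)[C@H]2C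
F2 | step 9 | methyl (2R)-2-hydroxy-2-{(1R,2R,3R)-3-hydroxy-4-oxo-2-[(1S,2R,4aS)-1,2,5,5-tetramethyl-1,2,3,4,4a,5,6,7-octahydronaphthalen-2-yl]cyclopentyl}acetate | COC(=O)[C@H](O)[C@@H]1CC(=O)[C@H](O)[C@H]1[C@]2(C)CC[C@@H]3C(=CCCC3(C)C)[C@H]2C
F3 | step 9 | (3R,4R)-3-[(1R)-1-hydroxy-2-methoxy-2-oxoethyl]-5-oxo-4-[(1S,2R,4aS)-1,2,5,5-tetramethyl-1,2,3,4,4a,5,6,7-octahydronaphthalen-2-yl]pentanoic acid | COC(=O)[C@H](O)[C@H](CC(=O)O)[C@@H](C=O)[C@]1(C)CC[C@@H]2C(=CCCC2(C)C)[C@H]1C
F4 | step 8 | methyl (1R,2S,4aS)-1,2,5,5-tetramethyl-1,2,3,4,4a,5,6,7-octahydronaphthalen-2-yl oxalate | C[C@]1(OC(=O)C(=O)OC)CC[C@@H]2C(=CCCC2(C)C)[C@H]1C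
F5 | step 8 | caesium 2-oxo-2-{[(1R,2S,4aS)-1,2,5,5-tetramethyl-1,2,3,4,4a,5,6,7-octahydronaphthalen-2-yl]oxy}acetate | C[C@]1(OC(=O)C(=O)[O-])CC[C@@H]2C(=CCCC2(C)C)[C@H]1C.[Cs+]
F6 | step 2 | 1-(3,3-dimethylcyclohex-1-en-1-yl)ethan-1-one | CC(=O)C1=CC(C)(C)CCC1
F7 | step 2 | (1S)-1-(3,3-dimethylcyclohex-1-en-1-yl)ethan-1-ol | C[C@H](O)C1=CC(C)(C)CCC1
F8 | step 2 | (1S)-1-(3,3-dimethylcyclohex-1-en-1-yl)ethyl pyridine-2-carboxylate | C[C@H](OC(=O)c1ccccn1)C1=CC(C)(C)CCC1
F9 | step 2 | 2-{2-[(1S,2E)-2-ethylidene-6,6-dimethylcyclohexyl]ethyl}-2-methyl-1,3-dioxolane | C/C=C1\CCCC(C)(C)[C@@H]1CCC1(C)OCCO1
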